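The excess is a race.

| setting | Friday's | Monday's | flask |
|---|---|---|---|
| left-handed substrate | 0.0020 M | 0.0020 M | 0.0020 M |
| right-handed substrate | 0.0020 M | 0.0020 M | 0.0020 M |
| partner | 2.2 mM | 2.2 mM | 2.20 mM |
| protic impurity | 0.10 mM | 0.10 mM | 0.100 mM |
| catalyst | 0.20 mM | 0.10 mM | 0.20 mM |
| remark | the very flask that is asked about, followed so far | run made earlier |  |
| time |  |  | 2.5 min |

- Friday's (time / s: right-handed substrate / %, left-handed substrate / %, left-handed product / %): 10.0: 42.7, 38.4, 13.3; 15.0: 38.2, 34.0, 17.4; 25.0: 35.1, 32.0, 19.3; 50.0: 32.6, 29.3, 26.3; 80.0: 30.1, 30.4, 26.2
- Monday's (time / min: right-handed substrate / %, left-handed substrate / %, left-handed product / %): 0.417: 41.6, 39.5, 13.5; 0.833: 38.7, 34.6, 18.9; 1.33: 35.8, 33.7, 21.0; 1.50: 33.3, 33.2, 21.4; 2.00: 33.4, 32.4, 22.2; 2.50: 32.9, 33.7, 23.0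

(standard deviation of a reading: 1 percentage point)

* whether the excess of right-handed substrate over left-handed substrate among what is left of the two reaches 98% by 2.5 min (no / yes)
* the highest excess of right-handed substrate over left-handed substrate among what is left of the two up to 2.5 min

- catalyst is single-handed; left-handed substrate and right-handed substrate are mirror images of each other, charged as a racemate, each of them at the stated concentration

At 80.0 s of Friday's run, 39.5% of the substrate had gone and 26.2% stood as left-handed product. Counting the remainder as right-handed product gives a selectivity factor near 1.97, and the left-handed form reacted in surplus by 12.9%, a share of 32.7% of what reacted. Yet the substrates then read 30.1% and 30.4%, so interconversion had handed that surplus back. Dividing it by the gap between them summed over Friday's run gives a relaxation rate of 0.0632 s⁻¹, a rough reading given the scatter of 1 percentage point. Its half-life of 11.0 s is short against 2.5 min.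

The first reading gives the pull, the substrate's fractional loss rate, as 0.0209 s⁻¹. Where making and relaxing balance, the excess is 8.13%: this balance excess is the surplus share times pull over pull plus relaxation.

So in this flask the excess, taken as a fraction, should leave zero with a slope of about 0.00683 s⁻¹ and bend within about 11.9 s. It should peak below the balance excess as partner fades, then sink toward zero once the substrate sum flattens near 60.5%. The 98% wanted stands far above this balance excess, so my answer is no.

The forecast says no and 6%: “The excess therefore peaks early at about 5–6% and then fades”.

The flask gives no and a top of 6.75%, below the balance excess.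

    partner + catalyst + left-handed substrate → catalyst + left-handed product (k = 1.12 × 10⁵ L² mol⁻² s⁻¹)
    partner + catalyst + right-handed substrate → catalyst + right-handed product (k = 52400 L² mol⁻² s⁻¹)
    left-handed substrate ⇌ right-handed substrate (k = 0.0281 s⁻¹)
    2 partner → homo dimer (k = 8.13 L mol⁻¹ s⁻¹)
    partner + protic impurity → quenched reagent (k = 13500 L mol⁻¹ s⁻¹)

The neighbouring flask charges 0.0088 M of partner, which multiplies the pull by 4.00. The same reckoning then gives a balance excess of 18.6%. At 2.50 min that flask holds 7.41% left-handed substrate and 7.65% right-handed substrate, and its excess has topped out at 20.6%.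

(The data are simulated on assumed constants; the scatter is artificial.)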